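The earlier runs and the new flask are simulated with made-up constants; scatter was added.

Early on in the delta run E lagged Q: at 2.50 min it read Q 3.9% and E 0%, so I took E as Q grown old.

| flask | D | J | G | temperature | remark | time |
|---|---|---|---|---|---|---|
| delta | 0.20 M | 0.10 M | 0.060 M | 15 °C | run made earlier |  |
| zeta | 0.20 M | 0.050 M | 0.060 M | 26 °C | run made earlier |  |
| eta | 0.20 M | 0.20 M | 0.060 M | 15 °C | run made earlier |  |
| cedar | 0.20 M (fed, over 8.0 min) | 0.100 M | 0.0600 M | 20 °C | all else is in the flask from the start; the feed brings no volume worth counting | 10 min |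
| ash | 0.20 M | 0.100 M (fed, over 8.0 min) | 0.0600 M | 20 °C | all else is in the flask from the start; the feed brings no volume worth counting | 10 min |
| larch | 0.20 M | 0.100 M | 0.0600 M | 20 °C | everything together at the start | 10 min |
| birch | 0.20 M (fed, over 8.0 min) | 0.100 M | 0.0600 M |  | the addition at 0 °C, then warmed to 20 °C; the feed brings no volume worth counting | 10 min |

| run | time / min | Q / % | E / % | D / % |
|---|---|---|---|---|
| delta | 2.50 | 3.9 | 0 | 95.3 |
| delta | 5.00 | 6.4 | 0.2 | 92.0 |
| delta | 8.00 | 8.6 | 2.7 | 86.9 |
| delta | 10.0 | 11.2 | 5.5 | 82.1 |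
| zeta | 1.50 | 1.2 | 1.4 | 96.2 |
| zeta | 3.00 | 5.0 | 2.4 | 94.5 |
| zeta | 5.00 | 3.3 | 2.9 | 89.4 |
| zeta | 6.00 | 4.7 | 6.7 | 88.9 |
| eta | 1.50 | 3.3 | 0 | 96.2 |
| eta | 3.00 | 8.2 | 0.2 | 89.5 |
| eta | 5.00 | 16.6 | 1.4 | 81.3 |
| eta | 6.00 | 25.5 | 4.9 | 69.1 |

(standard deviation of a reading: 1 percentage point)

- for Q the X are counted in
- as a solid, counted per litre of solution: X
- on the list of suspects stand: D + J + Z -> Q + 2 Z; D + J -> Q + Z; G + Z <-> L; X <-> Q; Q -> E

1. the flask with the highest share of Q in Q plus E ("all alike" if they lie within 1.5 percentage points) (cedar / ash / larch / birch / all alike)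
2. share of Q in Q plus E at the end, cedar
3. share of Q in Q plus E at the end, ash
4. share of Q in Q plus E at the end, larch
5. share of Q in Q plus E at the end, birch

I folded the flask into one age number, the loss constant of Q to E times the mean age of Q, a Damköhler number of that step, and I took the share of Q in Q plus E as e to minus that number. On the first round I took formation as steady, so the age was half the elapsed time. Then I went round again with the part of Q plus E formed by mid-run. That gave delta a mean age of 4.48 min and, from its last reading, a constant of 0.0893 min⁻¹. Zeta gave 3.45 min and 0.257 min⁻¹. Interpolating the logarithm over temperature gave 0.144 min⁻¹ at 20 °C and 0.0211 min⁻¹ at 0 °C.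

Larch, given delta's age, came to 0.646, a share of 52.4%. For cedar and ash I took the rate of formation as climbing through the feed and then holding, which made the age 3.44 min, the number 0.497 and the share 60.8% in both. For birch I counted the warm stretch, since the cold constant is smaller, and took Q as formed there. That gave 0.144, the lowest number, and a share of 86.6%. Was one number enough? Eta, unused so far, came to 81.2% against a reading of 83.9%.

The forecast, a little apart from mine, named birch, with 62%, 60%, 49% and 82% for cedar, ash, larch and birch: “Feeding D or J delays formation, so Q is younger and its share higher”.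

The flasks gave 70.1%, 70.2%, 63.6% and 86.4% in that order, with birch highest.

    D + J + Z → Q + 2 Z (k = 3.10 L² mol⁻² s⁻¹, Ea = 48.0 kJ mol⁻¹)
    D + J → Q + Z (k = 0.00410 L mol⁻¹ s⁻¹, Ea = 66.0 kJ mol⁻¹)
    G + Z ⇌ L, settled at all times (K = 620 L mol⁻¹, ΔH = −13.0 kJ mol⁻¹)
    X ⇌ Q, rate k4*(cs4 - [Q]) while solid is left; crystals form when [Q] > cs4 (solubility = 0.120 M, k = 0.320 s⁻¹)
    Q → E (k = 0.00200 s⁻¹, Ea = 81.0 kJ mol⁻¹)
    (constants at 20 °C)

At 10.0 min larch still made dissolved Q 2.36 times faster than it used it up. Its share reads back as an age number of 0.453, against my 0.646. For larch read at 2.5 min, taking formation as steady up to then, my number scales to 0.180, a share of 83.5%; the computed share is 86.5%.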